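The readings come from a simulation on assumed constants; the scatter is artificial.

Take the step from complex with one exchanged to isomer of the product as having come level, and reckon with that pair as one pool.

| setting | teal | red | violet | flask |
|---|---|---|---|---|
| starting complex | 0.035 M | 0.053 M | 0.071 M | 0.071 M |
| leaving ligand | 0.0355 M | 0.0355 M | 0.018 M | 0.0355 M |
| gas | 16 mM (held) | 16 mM (held) | 16 mM (held) | 16 mM (held) |
| remark | run made earlier | run made earlier | run made earlier |  |
| time |  |  |  | 20 min |

- teal (time / min: starting complex / %, complex with one exchanged / %, isomer of the product / %): 2.50: 42.3, 17.7, 27.2; 5.00: 37.0, 15.6, 35.9; 8.00: 35.0, 15.2, 38.9; 10.0: 34.9, 14.7, 39.6; 12.0: 34.8, 14.5, 40.4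
- red (time / min: starting complex / %, complex with one exchanged / %, isomer of the product / %): 1.00: 55.6, 21.1, 11.8; 3.00: 45.3, 17.0, 27.9; 6.00: 40.3, 14.6, 36.0; 8.00: 39.7, 14.8, 37.3; 12.0: 38.3, 14.4, 38.5
- violet (time / min: starting complex / %, complex with one exchanged / %, isomer of the product / %): 1.00: 55.2, 21.5, 12.7; 2.00: 47.1, 18.4, 23.0; 3.00: 44.0, 16.9, 28.1; 6.00: 39.2, 15.1, 36.2; 12.0: 37.7, 14.3, 38.7

(standard deviation of a reading: 0.3 percentage points)

- at the start none of the gas is in solution
- the reaction counts as stopped when no species that holds the starting complex changes by six tenths of a point or more over the second half of the time

- the state of affairs at 20 min: stopped, and by what, or still going (forward and back rates have come level / it is still moving / all of the starting complex has reacted)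
- conversion of starting complex at 20 min
- amount of complex with one exchanged at 20 min, in percent of the starting complex charged
- amount of isomer of the product at 20 min, in percent of the starting complex charged
- amount of complex with two exchanged at 20 min, in percent of the starting complex charged

Two amounts are reckoned here: the fractions of the charge in complex with one exchanged and in isomer of the product. The violet run has the same complex charge as the flask, and its last reading shows 38.7% of isomer against 14.3% of complex with one exchanged, a ratio of 2.71. This reading is the split, the isomer fraction over the one-exchanged fraction once the pair stands level. The last teal and red readings give 2.79 and 2.67, though their charges differ.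

Violet isomer closes on its last reading with a time of about 2.08 min, which is short against 20 min, so if the flask moves at a like pace, its forward and back rates should have come level.

Teal, red and the flask share one ligand charge and climb by equal steps of complex, 0.0180 M and 0.0180 M. The pool reads 54.9% in teal and 52.9% in red, so a straight line carried one more equal step gives an estimate of 50.9% for the flask. In this reckoning the split then divides that pool into 13.7% of complex with one exchanged and 37.2% of isomer.

The forecast says forward and back rates have come level, with conversion 59%, 14.1% of complex with one exchanged, 36.8% of isomer and 8.1% of complex with two exchanged, holding that “20 min should be at equilibrium”.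

At 20 min the flask shows forward and back rates have come level, with conversion 57.8%, 13.8% of complex with one exchanged, 37.3% of isomer and 4.28% of complex with two exchanged. The relaxation half-life of the pair by its own step is 0.669 min, short against 20 min.

    starting complex + incoming ligand ⇌ leaving ligand + complex with one exchanged (K = 1.70, k = 6.54 L mol⁻¹ s⁻¹)
    complex with one exchanged + incoming ligand ⇌ leaving ligand + complex with two exchanged (K = 1.61, k = 17.2 L mol⁻¹ s⁻¹)
    complex with two exchanged + incoming ligand ⇌ leaving ligand + complex with three exchanged (K = 3.00, k = 1.31 L mol⁻¹ s⁻¹)
    complex with one exchanged ⇌ isomer of the product (K = 2.70, k = 0.0126 s⁻¹)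
    gas ⇌ incoming ligand, rate k5*(csat - [incoming ligand]) (kL = 0.168 s⁻¹)

The split applied to the flask's 13.8% gives 37.4% of isomer, and the flask holds 37.3%. In a neighbour flask charged with 0.18 M of starting complex, the split applied to its 11.6% gives 31.4% of isomer; the computed amount there is 31.3%.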